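Divide the complex with two exchanged by the complex with one exchanged at the last readings of the east and south-east runs, and carry that ratio instead of either amount.

| flask | starting complex | incoming ligand | capture agent | remark | time |
|---|---|---|---|---|---|
| east | 27 mM | 19 mM | 8.1 mM | run made earlier |  |
| south-east | 27 mM | 54 mM | 8.1 mM | run made earlier |  |
| autumn | 27 mM | 21.6 mM | 8.10 mM |  | 3.0 d |
| winter | 27 mM | 40.5 mM | 8.10 mM |  | 3.0 d |
| summer | 27 mM | 13.5 mM | 8.10 mM |  | 3.0 d |

| run | time / h | complex with one exchanged / % | complex with two exchanged / % |
|---|---|---|---|
| east | 5.00 | 12.3 | 2.1 |
| east | 12.0 | 16.3 | 7.5 |
| east | 25.0 | 15.9 | 11.9 |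
| east | 40.0 | 12.7 | 13.2 |
| east | 48.0 | 11.9 | 12.5 |
| south-east | 5.00 | 22.2 | 14.6 |
| south-east | 12.0 | 21.2 | 32.2 |
| south-east | 25.0 | 18.1 | 41.8 |
| south-east | 40.0 | 17.9 | 42.7 |
| south-east | 48.0 | 17.7 | 42.2 |

(each reading ± 0.5 percentage points)

* which of these holds the largest part of the starting complex at the end of autumn (complex with one exchanged / complex with two exchanged / starting complex)
* which of these holds the largest part of the starting complex at the end of winter (complex with one exchanged / complex with two exchanged / starting complex)
* which of these holds the largest part of the starting complex at the end of summer (complex with one exchanged / complex with two exchanged / starting complex)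
* how much complex with one exchanged is there at the end of winter, in percent of the starting complex charged

- percentages count the starting complex that a species holds: one side product counts as two
- what may be going on: complex with one exchanged + capture agent -> trapped intermediate; starting complex + complex with one exchanged -> side product; starting complex + incoming ligand <-> leaving ligand + complex with one exchanged; complex with one exchanged + incoming ligand <-> leaving ligand + complex with two exchanged

The east ratio reads 1.04 at 40.0 h and 1.05 at 48.0 h, the south-east ratio 2.39 and 2.38, so both stand still within the scatter and may be carried to 3.0 d. But the two runs differ in incoming ligand: 0.704 and 2.00 of the starting complex charged. The ratio gain, the rise of the ratio per unit of that fraction, reads 1.03.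

Winter charges 1.50, so my reckoning gives a ratio of 1.87. The sum of both complexes, interpolated likewise, is 46.2%, which leaves 16.1% as complex with one exchanged. But that sum may not be still: in the east run it reads 25.9% and then 24.4%, so my figure may stand on the high side.

The forecast names starting complex for autumn, complex with two exchanged for winter and starting complex for summer, and gives 22% (17% to 27%) for winter, with mono standing for the complex with one exchanged and bis for the complex with two exchanged: “that gives about 22% mono and 29% bis”. Its winter ratio of 1.3 differs from mine.

Of the listed species, autumn ends with starting complex largest, winter with complex with two exchanged and summer with starting complex; winter holds 15.4% of complex with one exchanged.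

    complex with one exchanged + capture agent → trapped intermediate (k = 0.0110 L mol⁻¹ min⁻¹)
    starting complex + complex with one exchanged → side product (k = 0.0280 L mol⁻¹ min⁻¹)
    starting complex + incoming ligand ⇌ leaving ligand + complex with one exchanged (K = 2.10, k = 0.0370 L mol⁻¹ min⁻¹)
    complex with one exchanged + incoming ligand ⇌ leaving ligand + complex with two exchanged (K = 3.40, k = 0.0710 L mol⁻¹ min⁻¹)

In winter, at the concentrations as charged, the complex with one exchanged has a pseudo-first-order half-life of 0.17 d on the forward step to the complex with two exchanged, shorter than its 0.64 d towards side product. The winter ratio ends at 1.94; in the neighbouring flask, winter with 16 mM of starting complex, the ligand fraction is 2.53, the ratio gain gives 2.93, and that flask holds 3.17.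

(The readings are simulated on assumed constants.)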